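**Retrosynthetic overview**

1. Numbering used below: ring carbons C1 (C=O), C2 (OAc), C3 (CH3), C4 (CHOH), C5 (CH2), C6; exocyclic C7 (=C6) and C8 (CH–O-angeloyl). Enabling feature: in O–C4–C5–C6(=C7)–C8–O the C4 hydroxyl is homoallylic and the C8 oxygen allylic to the exocyclic C6=C7 bond, the signature of two successive carbonyl allylations by one C5–C6–C7 allyl unit; C1(=O)–C2(OAc)=C3(CH3)–C4 is a ring-opened 3-acetoxy-4-methylfuran.
2. Last disconnection, C4–C5: intramolecular allylboration of the C4 aldehyde by a tertiary C7 allylboronate; the cis keto aldehyde is released from the furan (temporary ring A) by singlet oxygen, and C7 hands its configuration to C4 and to the alkene geometry and disappears.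
3. C7–C8: asymmetric chromium-mediated allylation of 4-methylpent-3-enal by a γ-boryl allyl bromide (sets C7 and C8); the C8 ester follows by Yamaguchi acylation.
4. C6=C7 geometry and the furan–C6 bond: syn arylboration of a but-2-yn-1-ol ether with a 2-iodofuran made from 3-hydroxy-4-methylfuran-2(5H)-one.
5. Ring order: furan ring A first (step 3); carbocycle ring B last (step 12), formed in the operation that consumes ring A.

Key step: step 12

Remark: Bpin = 4,4,5,5-tetramethyl-1,3,2-dioxaborolan-2-yl.
Remark: in step 10 the ligand enantiomer is the one that directs the allyl group to the Re face of aldehyde 15; this assignment would be checked on a model aldehyde.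
Remark: 3 and 6 are racemic and 21 is a pair of bridgehead diastereomers; these centers vanish in the next transformation, so their SMILES carry no descriptors there.

**Step 1**
Reactants: 1 diethyl 2-methyl-3-oxobutanedioate; 2 formaldehyde
Product: 4 3-hydroxy-4-methylfuran-2(5H)-one, via keto lactone ester 3 (not isolated)
Conditions: K2CO3 (0.1 equiv), H2O, 0 °C to rt; then 6 M HCl, reflux
Reagents that add atoms: none
Why: Aldol addition of the doubly activated methine of 1 to formaldehyde, lactonisation onto the oxalyl ester and acid-mediated hydrolysis–decarboxylation of the β-keto ester 3 should give the enolised α-keto lactone, as in the established route to its 5-alkyl homologues; no stereocenter is formed.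

**Step 2**
Reactants: 4 3-hydroxy-4-methylfuran-2(5H)-one
Product: 5 4-methyl-3-[(triisopropylsilyl)oxy]furan-2(5H)-one
Conditions: TIPSCl, imidazole, DMF, rt
Reagents that add atoms: triisopropylsilyl chloride, CC(C)[Si](Cl)(C(C)C)C(C)C
Why: Silyl ether formation at the acidic enol protects the future C2 oxygen as a hindered, base-stable silyl enol ether.

**Step 3**
Reactants: 5 4-methyl-3-[(triisopropylsilyl)oxy]furan-2(5H)-one
Product: 7 triisopropyl[(4-methylfuran-3-yl)oxy]silane, via lactol 6 (not isolated)
Conditions: diisobutylaluminium hydride, CH2Cl2, −78 °C; then aq. citric acid, rt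
Reagents that add atoms: none
Why: Half-reduction of the butenolide stops at lactol 6, which loses water under mild acid and aromatises to the 3-silyloxyfuran (standard butenolide-to-furan conversion).

**Step 4**
Reactants: 7 triisopropyl[(4-methylfuran-3-yl)oxy]silane
Product: 8 [(2-iodo-4-methylfuran-3-yl)oxy]triisopropylsilane
Conditions: NIS, THF, −78 to 0 °C, dark
Reagents that add atoms: N-iodosuccinimide, O=C1CCC(=O)N1I
Why: Electrophilic aromatic iodination should occur at the α-position flanked by the ring oxygen and the silyloxy group, the most nucleophilic site of a 3-oxyfuran.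

**Step 5**
Reactants: 9 but-2-yn-1-ol
Product: 10 (but-2-yn-1-yloxy)(tert-butyl)dimethylsilane
Conditions: TBSCl, imidazole, CH2Cl2, rt
Reagents that add atoms: tert-butyldimethylsilyl chloride, CC(C)(C)[Si](C)(C)Cl
Why: Standard silylation of the primary alcohol removes the proton source that would otherwise intercept the alkenylcopper intermediate of step 6.

**Step 6**
Reactants: 10 (but-2-yn-1-yloxy)(tert-butyl)dimethylsilane; 8 [(2-iodo-4-methylfuran-3-yl)oxy]triisopropylsilane
Product: 11 tert-butyl{[(2E)-2-{4-methyl-3-[(triisopropylsilyl)oxy]furan-2-yl}-3-Bpin-but-2-en-1-yl]oxy}dimethylsilane (furyl cis to boryl)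
Conditions: B2pin2, CuCl (5 mol%), PCy3, Pd(OAc)2 (2 mol%), XPhos, NaOtBu, toluene, 50 °C
Reagents that add atoms: bis(pinacolato)diboron, CC1(C)OB(OC1(C)C)B1OC(C)(C)C(C)(C)O1
Why: Copper-catalysed syn-borylcupration of the alkyne should place boron on the methyl-bearing carbon and copper next to the inductively withdrawing CH2OSi group, and palladium-mediated coupling of that alkenylcopper with 8 proceeds with retention, so furyl and boryl end up cis on the tetrasubstituted alkene (alkyne arylboration by cooperative copper/palladium catalysis).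

**Step 7**
Reactants: 11 tert-butyl{[(2E)-2-{4-methyl-3-[(triisopropylsilyl)oxy]furan-2-yl}-3-Bpin-but-2-en-1-yl]oxy}dimethylsilane
Product: 12 2-{(2E)-1-[(tert-butyldimethylsilyl)oxy]-3-Bpin-but-2-en-2-yl}-4-methylfuran-3-yl acetate
Conditions: CsF, Ac2O, DMF, 0 °C
Reagents that add atoms: acetic anhydride, CC(=O)OC(C)=O
Why: Fluoride cleaves the aryl-type Si–O bond much faster than the alkyl silyl ether, and the furan-3-olate is trapped on oxygen by the anhydride (desilylative acetylation), which installs the acetate of the target before any base-sensitive group is present.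

**Step 8**
Reactants: 12 2-{(2E)-1-[(tert-butyldimethylsilyl)oxy]-3-Bpin-but-2-en-2-yl}-4-methylfuran-3-yl acetate
Product: 13 2-[(2Z)-1-bromo-3-Bpin-but-2-en-2-yl]-4-methylfuran-3-yl acetate (CH2Br cis to CH3)
Conditions: Ph3PBr2, CH2Cl2, 0 °C to rt
Reagents that add atoms: dibromotriphenylphosphorane, BrP(Br)(c1ccccc1)(c1ccccc1)c1ccccc1
Why: The phosphorane converts the primary allylic silyl ether directly into the bromide by SN2 displacement of an oxyphosphonium group, which leaves the alkene geometry, the boronate and the acetate untouched.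

**Step 9**
Reactants: 14 4-methylpent-3-en-1-ol
Product: 15 4-methylpent-3-enal
Conditions: Dess–Martin periodinane, CH2Cl2, 0 °C to rt
Reagents that add atoms: none
Why: Dess–Martin oxidation under non-basic conditions should give the β,γ-unsaturated aldehyde without migration of the double bond; it is used crude.

**Step 10**
Reactants: 13 2-[(2Z)-1-bromo-3-Bpin-but-2-en-2-yl]-4-methylfuran-3-yl acetate; 15 4-methylpent-3-enal
Product: 17 2-[(3S,4S)-4-hydroxy-3,7-dimethyl-3-Bpin-octa-1,6-dien-2-yl]-4-methylfuran-3-yl acetate, via trimethylsilyl ether 16 (not isolated)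
Conditions: CrCl2 (10 mol%), chiral bis(oxazolinyl)carbazole ligand (12 mol%), Mn, TMSCl, THF, 0 °C to rt; then aq. citric acid
Reagents that add atoms: none
Why: In this catalytic asymmetric Nozaki–Hiyama–Kishi allylation the γ,γ-disubstituted allylchromium reagent keeps its geometry and adds through its boron-bearing γ-carbon in a closed chair transition state with the aldehyde chain and the boryl group pseudoequatorial (hydroxyl anti to boron, which fixes the relative configuration), while the chiral ligand selects the Re face of 15 and so sets both new centers as S.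

**Step 11**
Reactants: 17 2-[(3S,4S)-4-hydroxy-3,7-dimethyl-3-Bpin-octa-1,6-dien-2-yl]-4-methylfuran-3-yl acetate; 18 angelic acid
Product: 20 (3S,4S)-2-(3-acetoxy-4-methylfuran-2-yl)-3,7-dimethyl-3-Bpin-octa-1,6-dien-4-yl (2Z)-2-methylbut-2-enoate, via mixed anhydride 19 (not isolated)
Conditions: 18, 2,4,6-trichlorobenzoyl chloride, Et3N, toluene, rt; then 17, toluene, 70 °C
Reagents that add atoms: none
Why: Yamaguchi esterification through mixed anhydride 19 should acylate the hindered secondary alcohol under conditions known to preserve the Z geometry of angelates; the stereocenters are not touched.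

**Step 12**
Reactants: 20 (3S,4S)-2-(3-acetoxy-4-methylfuran-2-yl)-3,7-dimethyl-3-Bpin-octa-1,6-dien-4-yl (2Z)-2-methylbut-2-enoate
Product: 24 (3S)-2-[(1E,5R)-3-acetoxy-5-hydroxy-4-methyl-2-oxocyclohex-3-en-1-ylidene]-6-methylhept-5-en-3-yl (2Z)-2-methylbut-2-enoate, via endoperoxide 21 (not isolated), via keto aldehyde 22 (not isolated), via borate ester 23 (not isolated)
Conditions: O2, visible light, tetraphenylporphyrin (cat.), CH2Cl2, −78 °C; then Me2S, −78 to 0 °C; pH 7 buffer
Reagents that add atoms: oxygen, O=O
Why: Singlet oxygen adds [4+2] across the 2,5-positions of the electron-rich furan to give endoperoxide 21, dimethyl sulfide reduces the O–O bond and the ring opens to keto aldehyde 22, in which the former furan carbons are the C1 ketone and the C4 aldehyde held cis by the former ring; the tertiary allylboronate then adds to the C4 aldehyde through a closed six-membered chair transition state with B–O bonding, forming C4–C5 with allylic transposition so that the boron-bearing C7 becomes the alkylidene carbon, and hydrolysis of borate 23 releases 24. The closest known reactions are the allylboration of aldehydes by α,α-disubstituted (tertiary) allylboronates and by 2-acyl- or 2-alkoxycarbonyl-substituted allylboronates, which transfer chirality from the boron-bearing carbon, and, for the topology, the Lewis acid carbonyl-ene cyclisation whose tether leaves the central carbon of the ene. Ring B closes as a six-membered ring whose tether joins the central allyl carbon C6 to the aldehyde carbon C4 (endo with respect to the C5=C6 bond, exo with respect to C4=O), so C3 sits pseudoaxial on the chair and the two six-membered arrays form a bicyclo[3.3.1]-like transition state. The C4 stereocenter is controlled by the (S)-configured C7: boron and the aldehyde oxygen must lie on the same face, and in the preferred chair the bulky C8 chain is pseudoaxial (away from the pinacol oxygens) while methyl is pseudoequatorial next to the C1 acyl group (least 1,2-allylic strain), which delivers 4R and the E alkene together, whereas the other chair would give the Z alkene with 4S. The step needs furan over trisubstituted alkene in the oxygenation (secured by the much higher rate of the furan cycloaddition, low temperature and limiting oxygen uptake), aldehyde over ketone (only C4 can reach the γ-carbon C5) and the first chair over the second (secured by the size difference between methyl and the C8 chain).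

**Compound list**

1 | diethyl 2-methyl-3-oxobutanedioate (diethyl oxalpropionate) | CCOC(=O)C(C)C(=O)C(=O)OCC | starting material
2 | formaldehyde (37% aqueous) | C=O | starting material
3 | ethyl 3-methyl-4,5-dioxooxolane-3-carboxylate (racemic) | CCOC(=O)C1(C)COC(=O)C1=O | intermediate
4 | 3-hydroxy-4-methylfuran-2(5H)-one | CC1=C(O)C(=O)OC1 | intermediate
5 | 4-methyl-3-[(triisopropylsilyl)oxy]furan-2(5H)-one | CC1=C(O[Si](C(C)C)(C(C)C)C(C)C)C(=O)OC1 | intermediate
6 | 4-methyl-3-[(triisopropylsilyl)oxy]-2,5-dihydrofuran-2-ol (racemic) | CC1=C(O[Si](C(C)C)(C(C)C)C(C)C)C(O)OC1 | intermediate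
7 | triisopropyl[(4-methylfuran-3-yl)oxy]silane | Cc1cocc1O[Si](C(C)C)(C(C)C)C(C)C | intermediate
8 | [(2-iodo-4-methylfuran-3-yl)oxy]triisopropylsilane | Cc1coc(I)c1O[Si](C(C)C)(C(C)C)C(C)C | intermediate
9 | but-2-yn-1-ol | CC#CCO | starting material
10 | (but-2-yn-1-yloxy)(tert-butyl)dimethylsilane | CC#CCO[Si](C)(C)C(C)(C)C | intermediate
11 | tert-butyl{[(2E)-2-{4-methyl-3-[(triisopropylsilyl)oxy]furan-2-yl}-3-Bpin-but-2-en-1-yl]oxy}dimethylsilane | C/C(B1OC(C)(C)C(C)(C)O1)=C(\CO[Si](C)(C)C(C)(C)C)c1occ(C)c1O[Si](C(C)C)(C(C)C)C(C)C | intermediate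
12 | 2-{(2E)-1-[(tert-butyldimethylsilyl)oxy]-3-Bpin-but-2-en-2-yl}-4-methylfuran-3-yl acetate | C/C(B1OC(C)(C)C(C)(C)O1)=C(\CO[Si](C)(C)C(C)(C)C)c1occ(C)c1OC(C)=O | intermediate
13 | 2-[(2Z)-1-bromo-3-Bpin-but-2-en-2-yl]-4-methylfuran-3-yl acetate | C/C(B1OC(C)(C)C(C)(C)O1)=C(\CBr)c1occ(C)c1OC(C)=O | intermediate
14 | 4-methylpent-3-en-1-ol | CC(C)=CCCO | starting material
15 | 4-methylpent-3-enal | CC(C)=CCC=O | intermediate
16 | 2-{(3S,4S)-3,7-dimethyl-3-Bpin-4-[(trimethylsilyl)oxy]octa-1,6-dien-2-yl}-4-methylfuran-3-yl acetate | C=C(c1occ(C)c1OC(C)=O)[C@@](C)(B1OC(C)(C)C(C)(C)O1)[C@@H](O[Si](C)(C)C)CC=C(C)C | intermediate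
17 | 2-[(3S,4S)-4-hydroxy-3,7-dimethyl-3-Bpin-octa-1,6-dien-2-yl]-4-methylfuran-3-yl acetate | C=C(c1occ(C)c1OC(C)=O)[C@@](C)(B1OC(C)(C)C(C)(C)O1)[C@@H](O)CC=C(C)C | intermediate
18 | angelic acid, (2Z)-2-methylbut-2-enoic acid | C/C=C(/C)C(=O)O | starting material
19 | (2Z)-2-methylbut-2-enoic 2,4,6-trichlorobenzoic anhydride | C/C=C(/C)C(=O)OC(=O)c1c(Cl)cc(Cl)cc1Cl | intermediate
20 | (3S,4S)-2-(3-acetoxy-4-methylfuran-2-yl)-3,7-dimethyl-3-Bpin-octa-1,6-dien-4-yl (2Z)-2-methylbut-2-enoate | C=C(c1occ(C)c1OC(C)=O)[C@@](C)(B1OC(C)(C)C(C)(C)O1)[C@@H](OC(=O)/C(C)=C\C)CC=C(C)C | intermediate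
21 | (3S,4S)-2-(6-acetoxy-5-methyl-2,3,7-trioxabicyclo[2.2.1]hept-5-en-1-yl)-3,7-dimethyl-3-Bpin-octa-1,6-dien-4-yl (2Z)-2-methylbut-2-enoate (both bridgehead diastereomers) | CC1=C(OC(C)=O)C2(OOC1O2)C(=C)[C@@](C)(B1OC(C)(C)C(C)(C)O1)[C@@H](OC(=O)/C(C)=C\C)CC=C(C)C | intermediate
22 | (2E,6S,7S)-3-acetoxy-2,6,10-trimethyl-5-methylidene-1,4-dioxo-6-Bpin-undeca-2,9-dien-7-yl (2Z)-2-methylbut-2-enoate (formyl cis to the ketone carbonyl) | O=C/C(C)=C(OC(C)=O)\C(=O)C(=C)[C@@](C)(B1OC(C)(C)C(C)(C)O1)[C@@H](OC(=O)/C(C)=C\C)CC=C(C)C | intermediate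
23 | O-(pinacolboryl) derivative of 24 at the ring hydroxyl | C/C=C(/C)C(=O)O[C@@H](CC=C(C)C)/C(C)=C1\C[C@@H](OB2OC(C)(C)C(C)(C)O2)C(C)=C(OC(C)=O)C1=O | intermediate
24 | (3S)-2-[(1E,5R)-3-acetoxy-5-hydroxy-4-methyl-2-oxocyclohex-3-en-1-ylidene]-6-methylhept-5-en-3-yl (2Z)-2-methylbut-2-enoate | C/C=C(/C)C(=O)O[C@@H](CC=C(C)C)/C(C)=C1\C[C@@H](O)C(C)=C(OC(C)=O)C1=O | target

**Step count and risks**

Total step count: 12. Longest linear sequence: 10 (steps 1–4, 6–8, 10–12); steps 5 and 9 are one-step side branches.

Step 10. What may go wrong: insufficient facial discrimination at the aldehyde by the chromium–ligand complex, partial loss of the allyl geometry by 1,3-metal shift before C–C bond formation, and boron–oxygen elimination from the β-oxido boronate. Fallback, from 13 back to 17: the C–C bond is made by allylboration instead of through an allylchromium reagent. Palladium-catalysed borylation of 13 (Pd2(dba)3, B2pin2, toluene, 50 °C) would give the allylic bis(boronate) 4-methyl-2-[(2E)-1,3-bis(Bpin)but-2-en-2-yl]furan-3-yl acetate F1. Only its allylboronate unit adds to 15 under a chiral BINOL-derived phosphoric acid catalyst (toluene, −30 °C) through a closed chair transition state, in which the fixed alkene geometry of F1 sets the relative configuration and the catalyst the absolute one, to give the O-boryl adduct F2. Aqueous work-up hydrolyses F2 to 17.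

Step 11. What may go wrong: slow acyl transfer to the neopentyl-type hydroxyl, isomerisation of the activated angeloyl unit to the tigloyl isomer on prolonged heating, and β-elimination of boron and the acyloxy group. Fallback, from 17 back to 20: the angelate double bond is built on the oxygen after acylation with an unhindered acid that cannot isomerise. 17 would be esterified with 2-[bis(2,2,2-trifluoroethoxy)phosphoryl]propanoic acid (N,N'-diisopropylcarbodiimide, DMAP cat., CH2Cl2, 0 °C) to the phosphonate ester F3. A Z-selective Horner–Wadsworth–Emmons reaction (Still–Gennari variant: KN(SiMe3)2, 18-crown-6, acetaldehyde, THF, −78 °C) then converts F3 into 20.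

Step 12. What may go wrong: competing ene reaction of singlet oxygen at the trisubstituted alkene, cycloaddition across the furan–vinyl diene, or over-oxidation of the endoperoxide, each diverting material before the allylboration. Fallback, from 20 back to 22: the furan is opened electrochemically instead of by cycloaddition. Constant-current anodic oxidation of 20 in methanol (carbon anode, LiClO4, 2,6-lutidine, −20 °C) should oxidise only the furan and give the 2,5-dimethoxy-2,5-dihydrofuran F4. Hydrolysis of this bis-acetal (pyridinium p-toluenesulfonate cat., acetone–water, 0 °C) releases keto aldehyde 22, which cyclises to 23 and gives 24 as in step 12.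

**Further compounds**

F1 | step 10 | 4-methyl-2-[(2E)-1,3-bis(Bpin)but-2-en-2-yl]furan-3-yl acetate | C/C(B1OC(C)(C)C(C)(C)O1)=C(\CB1OC(C)(C)C(C)(C)O1)c1occ(C)c1OC(C)=O
F2 | step 10 | 2-{(3S,4S)-3,7-dimethyl-3-Bpin-4-[(pinacolboryl)oxy]octa-1,6-dien-2-yl}-4-methylfuran-3-yl acetate | C=C(c1occ(C)c1OC(C)=O)[C@@](C)(B1OC(C)(C)C(C)(C)O1)[C@@H](OB1OC(C)(C)C(C)(C)O1)CC=C(C)C
F3 | step 11 | (3S,4S)-2-(3-acetoxy-4-methylfuran-2-yl)-3,7-dimethyl-3-Bpin-octa-1,6-dien-4-yl 2-[bis(2,2,2-trifluoroethoxy)phosphoryl]propanoate (mixture at the phosphonate α-carbon) | C=C(c1occ(C)c1OC(C)=O)[C@@](C)(B1OC(C)(C)C(C)(C)O1)[C@@H](OC(=O)C(C)P(=O)(OCC(F)(F)F)OCC(F)(F)F)CC=C(C)C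
F4 | step 12 | (3S,4S)-2-(3-acetoxy-2,5-dimethoxy-4-methyl-2,5-dihydrofuran-2-yl)-3,7-dimethyl-3-Bpin-octa-1,6-dien-4-yl (2Z)-2-methylbut-2-enoate (mixture of acetal diastereomers) | COC1OC(OC)(C(=C)[C@@](C)(B2OC(C)(C)C(C)(C)O2)[C@@H](OC(=O)/C(C)=C\C)CC=C(C)C)C(OC(C)=O)=C1C
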